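**Plan**

- Retrosynthesis: first the four MOM ethers and the C3 silyl ether are removed. Ring C is then cut at C4–C4a and C2–C3 in one operation, giving an O-aryl mixed acetal (ring A–O1–C2–ring B) and a C3–C4 unit, a 2-silyloxy ketene diethyl acetal. The acetal is cut at O1–C2 into a ring A phenol and a ring B aldehyde acetal.
- Enabling feature: once C2 is an oxocarbenium ion (stabilised by the 2,4,6-trioxygenated ring B), O1=C2 and the C8a=C4a π bond of ring A make a 2-oxadiene. C4a is the only unsubstituted carbon of ring A and lies ortho to O1 and O5 and para to O7.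
- Forward order: ring A is dressed first (geranyl between two identical OMOM groups, OH by C–H borylation/oxidation, prenyl ortho to that OH), which fixes 6-geranyl/8-prenyl by symmetry. The ring B aldehyde is made by ortho-lithiation, the two are joined as the mixed acetal, and ring C is closed last by a cationic [4+2] annulation.
- Stereochemistry: C2 comes from the chiral counter-anion of the acid catalyst in the annulation. C3 comes from the exo approach of the ketene acetal (2,3-trans, also the thermodynamically preferred arrangement). The E double bond comes in with geranyl bromide.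

Key step: step 11

Assumption: the sense of induction of the chiral acid in step 11 cannot be assigned in advance; the route is written with whichever catalyst enantiomer proves to deliver the (2R) product.

**Route**

Step 1
Reactants: 1 resorcinol
Product: 2 1,3-bis(methoxymethoxy)benzene
Conditions: NaH, MOMCl, DMF, 0 °C to rt
Reagents that add atoms: chloromethyl methyl ether, COCCl
Why: O-alkylation of the bis-phenoxide with an α-chloro ether (MOM protection); the MOM groups direct the metalation in step 2 and protect the phenols up to step 12.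

Step 2
Reactants: 2 1,3-bis(methoxymethoxy)benzene; 3 geranyl bromide
Product: 5 2-[(2E)-3,7-dimethylocta-2,6-dien-1-yl]-1,3-bis(methoxymethoxy)benzene, via aryllithium 4 (not isolated)
Conditions: n-BuLi, THF, 0 °C to rt; then CuBr·SMe2 (10 mol%), 3, −78 to 0 °C
Reagents that add atoms: none
Why: Directed ortho-metalation, in which both OMOM groups steer n-BuLi to the carbon between them, followed by copper-catalysed SN2 allylation that keeps the E double bond of geranyl bromide.

Step 3
Reactants: 5 2-[(2E)-3,7-dimethylocta-2,6-dien-1-yl]-1,3-bis(methoxymethoxy)benzene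
Product: 7 4-[(2E)-3,7-dimethylocta-2,6-dien-1-yl]-3,5-bis(methoxymethoxy)phenol, via aryl pinacol boronate 6 (not isolated)
Conditions: [Ir(OMe)(cod)]2 (1.5 mol%), 4,4'-di-tert-butyl-2,2'-bipyridine, B2pin2 (0.55 equiv), THF, 80 °C; then 30% H2O2, aq. NaOH, 0 °C
Reagents that add atoms: hydrogen peroxide, OO (phenol oxygen); bis(pinacolato)diboron, CC1(C)OB(OC1(C)C)B1OC(C)(C)C(C)(C)O1 (boryl group of intermediate 6 only)
Why: Sterically controlled iridium-catalysed aromatic C–H borylation should take the only ring hydrogen without an ortho substituent, and basic peroxide oxidation of the C–B bond, which leaves trisubstituted alkenes alone, gives the phenol.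

Step 4
Reactants: 7 4-[(2E)-3,7-dimethylocta-2,6-dien-1-yl]-3,5-bis(methoxymethoxy)phenol; 8 prenyl bromide
Product: 9 4-[(2E)-3,7-dimethylocta-2,6-dien-1-yl]-3,5-bis(methoxymethoxy)-2-(3-methylbut-2-en-1-yl)phenol
Conditions: NaH, toluene, 0 °C to rt; then 8, rt
Reagents that add atoms: none
Why: Ortho C-alkylation of a sodium phenoxide in a non-polar solvent; the two ortho positions are equivalent and the para position is blocked, so the free OH ends up between the prenyl group and the last ring hydrogen.

Step 5
Reactants: 10 5-methoxyresorcinol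
Product: 11 1-methoxy-3,5-bis(methoxymethoxy)benzene
Conditions: NaH, MOMCl, DMF, 0 °C to rt
Reagents that add atoms: chloromethyl methyl ether, COCCl
Why: MOM protection of both phenols by O-alkylation with an α-chloro ether.

Step 6
Reactants: 11 1-methoxy-3,5-bis(methoxymethoxy)benzene
Product: 13 4-methoxy-2,6-bis(methoxymethoxy)benzaldehyde, via aryllithium 12 (not isolated)
Conditions: n-BuLi, THF, 0 °C; then DMF, 0 °C to rt; H2O
Reagents that add atoms: N,N-dimethylformamide, CN(C)C=O
Why: Directed ortho-metalation between the two OMOM groups (stronger directors than OMe) followed by formylation with DMF.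

Step 7
Reactants: 13 4-methoxy-2,6-bis(methoxymethoxy)benzaldehyde
Product: 14 2-(dimethoxymethyl)-5-methoxy-1,3-bis(methoxymethoxy)benzene
Conditions: HC(OMe)3, MeOH, pyridinium p-toluenesulfonate (5 mol%), rt; Et3N quench
Reagents that add atoms: trimethyl orthoformate, COC(OC)OC
Why: Acid-catalysed acetalisation driven by the orthoformate as water scavenger, mild enough to leave the aryl MOM ethers intact.

Step 8
Reactants: 14 2-(dimethoxymethyl)-5-methoxy-1,3-bis(methoxymethoxy)benzene; 9 4-[(2E)-3,7-dimethylocta-2,6-dien-1-yl]-3,5-bis(methoxymethoxy)-2-(3-methylbut-2-en-1-yl)phenol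
Product: 16 1-[(2E)-3,7-dimethylocta-2,6-dien-1-yl]-4-{methoxy[4-methoxy-2,6-bis(methoxymethoxy)phenyl]methoxy}-2,6-bis(methoxymethoxy)-3-(3-methylbut-2-en-1-yl)benzene, via collidinium salt 15 (not isolated)
Conditions: TESOTf (1.2 equiv), 2,4,6-collidine (3 equiv), CH2Cl2, 0 °C; then 9, 0 °C to rt; basic alumina
Reagents that add atoms: none
Why: Mixed-acetal synthesis through a pyridinium-type salt, in which the silyl triflate ionises one methoxy group under collidine buffering and the phenol oxygen then displaces collidine (the one free ring carbon of 9 is flanked on both sides); the acetal carbon is formed racemic, which is of no consequence.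

Step 9
Reactants: 17 ethyl diethoxyacetate
Product: 18 2,2-diethoxyacetaldehyde
Conditions: DIBAL-H (1.05 equiv), CH2Cl2, −78 °C; aq. Rochelle salt
Reagents that add atoms: none
Why: Partial reduction of an α-alkoxy ester, which stops at the aldehyde stage because the chelated tetrahedral aluminium hemiacetal is stable at −78 °C.

Step 10
Reactants: 18 2,2-diethoxyacetaldehyde
Product: 19 tert-butyl[(2,2-diethoxyethenyl)oxy]dimethylsilane
Conditions: TBSOTf, Et3N, Et2O, 0 °C
Reagents that add atoms: tert-butyldimethylsilyl trifluoromethanesulfonate, CC(C)(C)[Si](C)(C)OS(=O)(=O)C(F)(F)F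
Why: Soft enolisation (silyl triflate and amine) gives the silyl enol ether, which is at the same time the ketene O,O-acetal of O-silyl glycolic acid and has no E/Z isomers because C1 carries two ethoxy groups.

Step 11
Reactants: 16 the O-aryl O-methyl mixed acetal; 19 tert-butyl[(2,2-diethoxyethenyl)oxy]dimethylsilane
Product: 22 (2R,3R)-3-[(tert-butyldimethylsilyl)oxy]-6-[(2E)-3,7-dimethylocta-2,6-dien-1-yl]-2-[4-methoxy-2,6-bis(methoxymethoxy)phenyl]-5,7-bis(methoxymethoxy)-8-(3-methylbut-2-en-1-yl)-2,3-dihydro-4H-chromen-4-one, via oxocarbenium ion 20 (not isolated), via diethyl ketal 21 (not isolated)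
Conditions: 19 (2.0 equiv), IDPi (imidodiphosphorimidate Brønsted acid from two homochiral 3,3'-bis[3,5-bis(trifluoromethyl)phenyl]-1,1'-bi-2-naphthol units, N-triflyl on both phosphorus atoms; 5 mol% of the enantiomer selected for (2R,3R)-22), methallyltrimethylsilane (1.2 equiv), toluene, −78 °C; Et3N; then 0.5 M aq. oxalic acid, THF, 0 °C
Reagents that add atoms: water, O (carbonyl oxygen at C4 on ketal hydrolysis)
Why: Proposed new method: the silylated chiral imidodiphosphorimidate (formed from the acid and methallyltrimethylsilane) should abstract the methoxy group of 16 at its more basic, unhindered alkyl oxygen to give the O-aryl oxocarbenium ion 20 paired with the chiral anion; C3 of ketene acetal 19 then adds to C2, the diethoxycarbenium ion so formed at C4 is captured by C4a of ring A, and the proton released re-forms the silyl Lewis acid with the allylsilane. The closest known reaction types are the Lewis-acid-promoted oxa-Povarov [4+2] annulation of O-aryl oxocarbenium ions with alkenes, the chiral-acid-catalysed aza-Povarov reaction and counter-anion-directed Mukaiyama-type additions of ketene acetals to oxocarbenium ions; an α-oxygenated ketene O,O-acetal as the 2π partner and enantiocontrol on an acyclic O-aryl oxocarbenium ion have not been shown. Ring C closes by 6-exo-trig attack of the aromatic C4a=C8a π bond on the carbenium carbon (an intramolecular Friedel–Crafts alkylation that completes the formal [4+2]), and any open-chain orthoester formed by capture of that carbenium ion by MeOSiMe3 should re-ionise and funnel to the ring-closed ketal. C2 is set by the chiral counter-anion, which shields one face of the planar oxocarbenium ion, and C3 by the exo (antiperiplanar) approach that keeps the OTBS group away from ring A and gives the 2,3-trans relationship, which is also the thermodynamically preferred one. The step needs ionisation towards the aryloxy and not the methoxy oxocarbenium ion (secured by silyl binding at the methoxy oxygen), capture of 20 by 19 ahead of the neighbouring prenyl double bond and of other arene carbons (secured by the far higher nucleophilicity of the ketene acetal, used in excess), and ring closure at one site only (secured because C4a is the single unsubstituted position of ring A). The ketal 21 is hydrolysed to ketone 22 by the aqueous oxalic acid work-up.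

Step 12
Reactants: 22 the MOM- and TBS-protected (2R,3R)-dihydroflavonol
Product: 23 (2R,3R)-2-(2,6-dihydroxy-4-methoxyphenyl)-6-[(2E)-3,7-dimethylocta-2,6-dien-1-yl]-3,5,7-trihydroxy-8-(3-methylbut-2-en-1-yl)-2,3-dihydro-4H-chromen-4-one
Conditions: 2 M aq. HCl, MeOH, rt to 40 °C, short reaction time
Reagents that add atoms: none
Why: Acid-catalysed methanolysis of the four aryl MOM acetals and of the secondary silyl ether, a standard end game for prenylated flavanones; no stereocentre is formed, and temperature and time are kept low to avoid ionisation at C2 and cyclisation of the prenyl and geranyl groups onto neighbouring phenols.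

**Compound list**

1 | resorcinol (benzene-1,3-diol) | Oc1cccc(O)c1 | starting material
2 | 1,3-bis(methoxymethoxy)benzene | COCOc1cccc(OCOC)c1 | intermediate
3 | geranyl bromide, (2E)-1-bromo-3,7-dimethylocta-2,6-diene | BrC/C=C(\C)CCC=C(C)C | starting material
4 | [2,6-bis(methoxymethoxy)phenyl]lithium | [Li]c1c(OCOC)cccc1OCOC | intermediate
5 | 2-[(2E)-3,7-dimethylocta-2,6-dien-1-yl]-1,3-bis(methoxymethoxy)benzene | COCOc1cccc(OCOC)c1C/C=C(\C)CCC=C(C)C | intermediate
6 | 2-{4-[(2E)-3,7-dimethylocta-2,6-dien-1-yl]-3,5-bis(methoxymethoxy)phenyl}-4,4,5,5-tetramethyl-1,3,2-dioxaborolane | CC1(C)OB(OC1(C)C)c1cc(OCOC)c(C/C=C(\C)CCC=C(C)C)c(OCOC)c1 | intermediate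
7 | 4-[(2E)-3,7-dimethylocta-2,6-dien-1-yl]-3,5-bis(methoxymethoxy)phenol | Oc1cc(OCOC)c(C/C=C(\C)CCC=C(C)C)c(OCOC)c1 | intermediate
8 | prenyl bromide, 1-bromo-3-methylbut-2-ene | BrCC=C(C)C | starting material
9 | 4-[(2E)-3,7-dimethylocta-2,6-dien-1-yl]-3,5-bis(methoxymethoxy)-2-(3-methylbut-2-en-1-yl)phenol | Oc1cc(OCOC)c(C/C=C(\C)CCC=C(C)C)c(OCOC)c1CC=C(C)C | intermediate
10 | 5-methoxyresorcinol (5-methoxybenzene-1,3-diol) | COc1cc(O)cc(O)c1 | starting material
11 | 1-methoxy-3,5-bis(methoxymethoxy)benzene | COCOc1cc(OC)cc(OCOC)c1 | intermediate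
12 | [4-methoxy-2,6-bis(methoxymethoxy)phenyl]lithium | [Li]c1c(OCOC)cc(OC)cc1OCOC | intermediate
13 | 4-methoxy-2,6-bis(methoxymethoxy)benzaldehyde | COCOc1cc(OC)cc(OCOC)c1C=O | intermediate
14 | 2-(dimethoxymethyl)-5-methoxy-1,3-bis(methoxymethoxy)benzene | COCOc1cc(OC)cc(OCOC)c1C(OC)OC | intermediate
15 | 1-{methoxy[4-methoxy-2,6-bis(methoxymethoxy)phenyl]methyl}-2,4,6-trimethylpyridinium trifluoromethanesulfonate | COC(c1c(OCOC)cc(OC)cc1OCOC)[n+]1c(C)cc(C)cc1C.[O-]S(=O)(=O)C(F)(F)F | intermediate
16 | 1-[(2E)-3,7-dimethylocta-2,6-dien-1-yl]-4-{methoxy[4-methoxy-2,6-bis(methoxymethoxy)phenyl]methoxy}-2,6-bis(methoxymethoxy)-3-(3-methylbut-2-en-1-yl)benzene (racemic at the acetal carbon) | COC(Oc1cc(OCOC)c(C/C=C(\C)CCC=C(C)C)c(OCOC)c1CC=C(C)C)c1c(OCOC)cc(OC)cc1OCOC | intermediate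
17 | ethyl diethoxyacetate | CCOC(OCC)C(=O)OCC | starting material
18 | 2,2-diethoxyacetaldehyde | CCOC(OCC)C=O | intermediate
19 | tert-butyl[(2,2-diethoxyethenyl)oxy]dimethylsilane | CCOC(OCC)=CO[Si](C)(C)C(C)(C)C | intermediate
20 | [4-methoxy-2,6-bis(methoxymethoxy)benzylidene]{4-[(2E)-3,7-dimethylocta-2,6-dien-1-yl]-3,5-bis(methoxymethoxy)-2-(3-methylbut-2-en-1-yl)phenyl}oxonium (counter-ion: the chiral imidodiphosphorimidate anion) | COc1cc(OCOC)c(C=[O+]c2cc(OCOC)c(C/C=C(\C)CCC=C(C)C)c(OCOC)c2CC=C(C)C)c(OCOC)c1 | intermediate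
21 | (2R,3R)-3-[(tert-butyldimethylsilyl)oxy]-4,4-diethoxy-6-[(2E)-3,7-dimethylocta-2,6-dien-1-yl]-2-[4-methoxy-2,6-bis(methoxymethoxy)phenyl]-5,7-bis(methoxymethoxy)-8-(3-methylbut-2-en-1-yl)chromane | COc1cc(OCOC)c([C@H]2Oc3c(CC=C(C)C)c(OCOC)c(C/C=C(\C)CCC=C(C)C)c(OCOC)c3C(OCC)(OCC)[C@@H]2O[Si](C)(C)C(C)(C)C)c(OCOC)c1 | intermediate
22 | (2R,3R)-3-[(tert-butyldimethylsilyl)oxy]-6-[(2E)-3,7-dimethylocta-2,6-dien-1-yl]-2-[4-methoxy-2,6-bis(methoxymethoxy)phenyl]-5,7-bis(methoxymethoxy)-8-(3-methylbut-2-en-1-yl)-2,3-dihydro-4H-chromen-4-one | COc1cc(OCOC)c([C@H]2Oc3c(CC=C(C)C)c(OCOC)c(C/C=C(\C)CCC=C(C)C)c(OCOC)c3C(=O)[C@@H]2O[Si](C)(C)C(C)(C)C)c(OCOC)c1 | intermediate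
23 | (2R,3R)-2-(2,6-dihydroxy-4-methoxyphenyl)-6-[(2E)-3,7-dimethylocta-2,6-dien-1-yl]-3,5,7-trihydroxy-8-(3-methylbut-2-en-1-yl)-2,3-dihydro-4H-chromen-4-one | COc1cc(O)c([C@H]2Oc3c(CC=C(C)C)c(O)c(C/C=C(\C)CCC=C(C)C)c(O)c3C(=O)[C@@H]2O)c(O)c1 | target

**Count and risks**

Total step count: 12. Longest linear sequence: 7 steps (steps 1, 2, 3, 4, 8, 11, 12, from resorcinol).

Steps most likely to fail:

1. Step 11 (Proposed new method). Possible failures as processes:
   - ionisation in the wrong direction (loss of the aryloxy group instead of the methoxy group);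
   - capture of the oxocarbenium ion by the neighbouring prenyl double bond (Prins) or by an arene carbon of a second molecule;
   - capture of the C4 carbenium ion by a MOM oxygen of ring B instead of C4a;
   - poor facial selectivity within the ion pair, or exo/endo leakage at C3;
   - re-ionisation at C2 of the product.

   Fallback with known chemistry, setting out from 16 and returning at 22: (4S)-4-isopropyl-1,3-thiazolidine-2-thione is N-acylated with (tert-butyldimethylsilyloxy)acetyl chloride to the glycolyl imide (4S)-3-{[(tert-butyldimethylsilyl)oxy]acetyl}-4-isopropyl-1,3-thiazolidine-2-thione F1. Its chlorotitanium enolate (TiCl4, i-Pr2NEt, CH2Cl2, −78 °C) is added to 16 activated by BF3·OEt2, which should give the 2,3-anti adduct F2 with both centres set by the auxiliary (stereoselective addition of a chiral titanium enolate to an acetal-derived oxocarbenium ion). LiOH in aqueous THF removes the auxiliary to give the 3-aryloxy-2-silyloxy acid F3. Activation with 1-chloro-N,N,2-trimethylprop-1-en-1-amine and intramolecular Friedel–Crafts acylation at C4a close ring C to 22.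

2. Step 8. Possible failures: C-alkylation of ring A of 9 in place of O-alkylation, and re-ionisation of the very labile mixed acetal during isolation.

   Fallback, setting out from 13 and 9 and returning at 16: NaBH4 in MeOH reduces 13 to [4-methoxy-2,6-bis(methoxymethoxy)phenyl]methanol F4. Mitsunobu etherification (PPh3, diisopropyl azodicarboxylate, THF) with phenol 9 gives the benzyl aryl ether F5. Oxidation of its benzylic position, activated by the three oxygens of ring B, with DDQ in CH2Cl2/MeOH over NaHCO3 should give 16 (oxidative acetalisation of the kind known for p-methoxybenzyl ethers).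

3. Step 12. Possible failures: acid-induced cyclisation of the prenyl or geranyl group onto a freed neighbouring phenol, and ionisation at C2 (benzylic to the trioxygenated ring B) with ring opening or loss of configuration.

   Fallback, setting out from 22 and returning at 23: TMSOTf and 2,2'-bipyridyl in CH2Cl2 at 0 °C exchange the four aryl MOM groups for trimethylsilyl groups without protic acid to give the pentasilyl ether F6. HF·pyridine buffered with pyridine in THF at 0 °C then removes all five silyl groups.

Further compounds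
F1 | step 11 | (4S)-3-{[(tert-butyldimethylsilyl)oxy]acetyl}-4-isopropyl-1,3-thiazolidine-2-thione | CC(C)[C@H]1CSC(=S)N1C(=O)CO[Si](C)(C)C(C)(C)C
F2 | step 11 | 2,3-anti adduct, (4S)-3-[3-aryloxy-3-aryl-2-(tert-butyldimethylsilyloxy)propanoyl]-4-isopropyl-1,3-thiazolidine-2-thione with the C2/C3 arrangement of the target | COc1cc(OCOC)c([C@@H](Oc2cc(OCOC)c(C/C=C(\C)CCC=C(C)C)c(OCOC)c2CC=C(C)C)[C@@H](O[Si](C)(C)C(C)(C)C)C(=O)N2[C@@H](C(C)C)CSC2=S)c(OCOC)c1
F3 | step 11 | 3-aryloxy-3-aryl-2-(tert-butyldimethylsilyloxy)propanoic acid with the C2/C3 arrangement of the target | COc1cc(OCOC)c([C@@H](Oc2cc(OCOC)c(C/C=C(\C)CCC=C(C)C)c(OCOC)c2CC=C(C)C)[C@@H](O[Si](C)(C)C(C)(C)C)C(=O)O)c(OCOC)c1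
F4 | step 8 | [4-methoxy-2,6-bis(methoxymethoxy)phenyl]methanol | COCOc1cc(OC)cc(OCOC)c1CO
F5 | step 8 | 1-[(2E)-3,7-dimethylocta-2,6-dien-1-yl]-4-{[4-methoxy-2,6-bis(methoxymethoxy)phenyl]methoxy}-2,6-bis(methoxymethoxy)-3-(3-methylbut-2-en-1-yl)benzene | COCOc1cc(OC)cc(OCOC)c1COc1cc(OCOC)c(C/C=C(\C)CCC=C(C)C)c(OCOC)c1CC=C(C)C
F6 | step 12 | (2R,3R)-3-[(tert-butyldimethylsilyl)oxy]-6-[(2E)-3,7-dimethylocta-2,6-dien-1-yl]-2-[4-methoxy-2,6-bis(trimethylsilyloxy)phenyl]-8-(3-methylbut-2-en-1-yl)-5,7-bis(trimethylsilyloxy)-2,3-dihydro-4H-chromen-4-one | COc1cc(O[Si](C)(C)C)c([C@H]2Oc3c(CC=C(C)C)c(O[Si](C)(C)C)c(C/C=C(\C)CCC=C(C)C)c(O[Si](C)(C)C)c3C(=O)[C@@H]2O[Si](C)(C)C(C)(C)C)c(O[Si](C)(C)C)c1
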